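**Numbering used throughout (fixed by the steps below):** 1 phloroglucinol; 2 phlorisovalerophenone; 3 its monoprenyl derivative (not isolated); 4 the gem-diprenyl triketone; 5 (S)-limonene; 6 its ozonide (not isolated); 7 the seco keto aldehyde; 8 the cyclopentane hydroxy aldehyde (not isolated); 9 the alkylidene triketone (not isolated); 10 the target.

## Analysis of the target

Target 10 (C31H46O5) is two rings joined through one methylene carbon, C7'. Ring A (C1–C6) is a dearomatised acylphloroglucinol of the hop β-acid type: C1 is a ketone, C2 carries the 3-methylbutanoyl group, C3 and C5 are enolised, C4 carries C7', and C6 is a quaternary carbon with two prenyl groups. Ring A has no stereocentre and exists as a set of enol tautomers. Ring B (C1'–C5') is a cyclopentane with three contiguous stereocentres: C1' (R) bears C7', C2' (S) is a tertiary carbinol with a methyl group, and C5' (S) bears an isopropenyl group. C7' is cis to the hydroxyl on C2' and trans to the isopropenyl group on C5', so it is trans to both neighbouring carbon substituents.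

The feature the route exploits is the array C7'–C1'–C2'(OH)(CH3) together with the carbon count of ring B. C7', ring B, the methyl and the isopropenyl group form a p-menthane skeleton in which one ring carbon (C7') has been pushed out of the ring. With C7' read as a carbonyl carbon, the array is a β-hydroxy aldehyde, an aldol retron across C1'–C2'. C7' also sits on C4, the only C–H position of a cyclic vinylogous acid, which is the signature of a Knoevenagel condensation followed by reduction.

The sensitive groups are:
- the enolised β-triketone (acidic, ambident O/C nucleophile, readily oxidised by air);
- the tertiary alcohol (prone to dehydration and to cyclodehydration onto the C3 or C5 enol oxygen);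
- two prenyl olefins and an isopropenyl group, which forbid hydrogenation, unselective electrophilic oxidants and strong acids.

The difficulty is to set three adjacent stereocentres on a small ring, one of them a tertiary alcohol, and to join that ring through a hindered methylene to an unprotected, polyfunctional acid.

## Retrosynthetic reasoning

**C4–C7' (10 ⇒ 9 ⇒ 4 + 8).** The first cut is the only bond between the achiral half and the chiral half. In the forward direction C7' arrives as the aldehyde carbon of 8, condenses with C4 of 4 to the alkylidene triketone 9, and 9 is reduced at C7' by an organic hydride donor. The cut is made here because C4 is the only C–H nucleophile of 4, so no protecting group or regiochemical control is needed. C7' at the aldehyde oxidation level is also exactly what the next disconnection leaves behind. The forward reaction must be neutral and mild enough to keep the tertiary alcohol of 8 and the C1' configuration.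

**C1'–C2' (8 ⇒ 7).** The second cut is the aldol bond of ring B. It opens the cyclopentane to the acyclic keto aldehyde 7, which has a single stereocentre (the future C5'). The forward reaction is an enamine-mediated 5-enolexo aldol. It must use the aldehyde as donor and the methyl ketone as acceptor, must stop before dehydration, and must set C1' and C2' relative to C5'. Cutting C1'–C2' rather than C1'–C5' or C2'–C3' is what turns ring B into a known seco-terpene.

**Ring cleavage (7 ⇒ 6 ⇒ 5).** Compound 7 is (S)-limonene 5 with its ring double bond cleaved. Seen from the target, ring B plus C7' is the six-membered ring of 5 after scission between the methyl-bearing carbon and its olefinic neighbour and re-closure one carbon further on. The hardest ring of the target thus arises by contraction of a commodity terpene ring. The C4 stereocentre of 5 becomes C5' unchanged, with the same S descriptor. The forward reaction (ozonolysis through ozonide 6) must cleave the trisubstituted ring olefin and spare the isopropenyl group.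

**Two C6–prenyl bonds (4 ⇒ 3 ⇒ 2).** Both prenyl groups on C6 are disconnected to phlorisovalerophenone 2. The forward reaction is a dearomative gem-C-alkylation through the monoprenyl compound 3. It creates no stereocentre and is placed early, on cheap material, because its regioselectivity is its weak point.

**Acyl–arene bond (2 ⇒ 1).** The 3-methylbutanoyl group is disconnected by Friedel–Crafts logic to phloroglucinol 1.

## Alternatives that were turned down

**Alternative 1:** (the textbook disconnection) C4–C7' as an enolate alkylation. The cyclopentane would be built separately and converted into the primary iodide A1, (1S,2R,3S)-2-(iodomethyl)-1-methyl-3-(prop-1-en-2-yl)cyclopentan-1-ol. The forward key step is C-alkylation of the anion of 4 with A1. It was turned down for three reasons: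
- A1 is a β,β-disubstituted primary halide flanked by a quaternary carbinol and a branched methine, so SN2 attack by a stabilised, hindered carbon nucleophile would be slow.
- The anion of 4 is ambident and prefers O-alkylation with unactivated alkyl halides.
- Under base, A1 is a γ-iodo alkoxide that can close to an oxetane or undergo Grob fragmentation of ring B.

A1 would also have to be made from a carbonyl compound such as 8 by two extra redox/activation steps, so it costs more steps and delivers a worse bond-forming reaction.

**Alternative 2:** (the biomimetic disconnection) the C1'–C5' bond of ring B inside a geranyl side chain. The precursor would be the 4-geranyl analogue A2. The forward key step would be an oxidative cyclisation joining geranyl C2 to C6, placing oxygen on C3 and ending with proton loss to the isopropenyl group. It was turned down on mechanism: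
- The polar version needs a 2,3-epoxide to be opened at C2 by the 6,7-olefin with both epoxide carbons inside the new ring. This is a geometrically disfavoured endo opening, and a Lewis acid would ionise the tertiary C3–O bond instead.
- The enol oxygens at C3 and C5 of ring A lie closer than the olefin and would trap the epoxide or cation as chromane or furan ethers.
- No oxidant distinguishes the geranyl 2,3-olefin from the two prenyl olefins and the 6,7-olefin.
- A concerted ene variant would give the 1,2-cis arrangement of C7' and isopropenyl, opposite to the target.
- Nothing controls the absolute configuration.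

**Alternative 3:** conjugate addition/enolate trapping on a five-membered enone, cutting C5'–isopropenyl, C1'–C7' and C2'–CH3. Enantioselective conjugate addition of an isopropenyl nucleophile to cyclopent-2-en-1-one and trapping of the enolate with a 2,4,6-trimethoxybenzyl electrophile would give the trans ketone A3. Methyl addition anti to the benzyl group would then set C2'. This forms the C1'–C7' bond and two stereocentres in one operation. It was turned down because ring A cannot take part as such: its acidic protons would quench the enolate, and its methylene quinone-methide form is not a storable electrophile. A protected arene must therefore be carried, and ring A would have to be finished afterwards by threefold demethylation, Friedel–Crafts acylation and dearomative diprenylation. The Lewis and Brønsted acids of those steps would ionise the tertiary alcohol and add to the isopropenyl group. With the protecting-group steps this would need, the route would be more than twice as long as the chosen one.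

Key step: step 4

Assumption: the β-triketone of 4, 9 and 10 is one rapidly equilibrating set of enol tautomers; each SMILES shows one tautomer, for 10 the one of the given structure.

## Route

Step 1
Reactants: 1 phloroglucinol (benzene-1,3,5-triol)
Product: 2 phlorisovalerophenone (3-methyl-1-(2,4,6-trihydroxyphenyl)butan-1-one)
Conditions: isovaleryl chloride (1.0 equiv), AlCl3 (3 equiv), PhNO2/CH2Cl2, 0 °C to 45 °C; then ice/aq. HCl
Reagents that add atoms: isovaleryl chloride (3-methylbutanoyl chloride), CC(C)CC(=O)Cl
Why: Friedel–Crafts C-acylation of the electron-rich triol; the first acyl group, chelated to aluminium, deactivates the ring so that mono-acylation should dominate, and any O-acyl ester rearranges to the ketone under the same conditions (Fries rearrangement). No stereocentre is involved.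

Step 2
Reactants: 2 phlorisovalerophenone
Product: 4 3,5-dihydroxy-2-(3-methylbutanoyl)-6,6-bis(3-methylbut-2-en-1-yl)cyclohexa-2,4-dien-1-one (gem-diprenyl triketone), via monoprenyl phlorisovalerophenone 3 (not isolated)
Conditions: NaOMe (3 equiv), MeOH, −10 °C; prenyl bromide (2.0 equiv, slow addition), −10 °C to rt, N2; then 1 M HCl; NaHCO3 extraction and chromatography
Reagents that add atoms: prenyl bromide (1-bromo-3-methylbut-2-ene), CC(C)=CCBr
Why: Dearomative gem-C-alkylation of an acylphloroglucinolate, the alkylation type used for hop β-acids and gem-dialkylated acylphloroglucinols: methanol solvates the oxygens and steers the allylic bromide to carbon, and after the first prenylation (3) the prenylated carbon is the most electron-rich site, so the second prenyl group is expected to enter there and give the stabilised vinylogous-acid anion of 4. The aromatic 3,5-diprenyl isomer and triprenylated material are the expected by-products, and 4, being the stronger acid, should be separable by bicarbonate extraction and chromatography. No stereocentre is formed.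

Step 3
Reactants: 5 (S)-(−)-limonene ((4S)-1-methyl-4-(prop-1-en-2-yl)cyclohex-1-ene)
Product: 7 (3S)-6-oxo-3-(prop-1-en-2-yl)heptanal, via limonene ozonide 6 (not isolated)
Conditions: O3/O2 (1.0 equiv, calibrated stream), CH2Cl2, −78 °C; then PPh3 (1.1 equiv), −78 °C to rt
Reagents that add atoms: ozone, [O-][O+]=O
Why: Ozonolysis (Criegee mechanism) of the trisubstituted ring olefin, which is more electron-rich than the 1,1-disubstituted isopropenyl group and should react first with one equivalent of ozone at −78 °C; PPh3 reduces ozonide 6 to the ketone and the aldehyde. The stereocentre of 5 is not touched and is not α to either new carbonyl group, so it cannot epimerise.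

Step 4
Reactants: 7 (3S)-6-oxo-3-(prop-1-en-2-yl)heptanal; 4 3,5-dihydroxy-2-(3-methylbutanoyl)-6,6-bis(3-methylbut-2-en-1-yl)cyclohexa-2,4-dien-1-one
Product: 10 3,5-dihydroxy-4-{[(1R,2S,5S)-2-hydroxy-2-methyl-5-(prop-1-en-2-yl)cyclopentyl]methyl}-2-(3-methylbutanoyl)-6,6-bis(3-methylbut-2-en-1-yl)cyclohexa-2,4-dien-1-one (CNP0332156.1), via hydroxy aldehyde 8 (not isolated), via alkylidene triketone 9 (not isolated)
Conditions: D-proline (20 mol%), CH2Cl2 (0.1 M), rt, until 7 is consumed; then 4 (1.0 equiv), Hantzsch ester (diethyl 2,6-dimethyl-1,4-dihydropyridine-3,5-dicarboxylate, 1.1 equiv), rt, N2, dark; reverse-phase chromatography with degassed solvents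
Reagents that add atoms: none
Why: D-Proline condenses with the aldehyde of 7 rather than with the methyl ketone, and the E-enamine carbon (future C1') adds to the ketone carbon (future C2') in a 5-(enolexo)-exo-trig closure, the aldol type known as proline-catalysed enolexo aldolisation of dicarbonyl compounds; the same C–C bond is formed, with subsequent dehydration, in the classical amine/acid cyclisation of this keto aldehyde, and the milder conditions here are meant to stop at the aldol. This closes ring B and completes the contraction of the six-membered ring of 5 to a cyclopentane, with one former ring carbon left outside as C7'. C1' is set trans to the isopropenyl group because the C5' substituent turns away from the enamine CH=N unit in the forming ring, and the D enantiomer of the catalyst is chosen because carboxylic-acid-directed attack on its enamine gives R at C1', the same sense as this substrate bias. C2' is set by the hydrogen bond from the proline carboxyl group to the ketone oxygen, which holds that oxygen gauche to the enamine carbon in a cis-fused bicyclic transition state and so places OH cis and methyl trans to the formyl group; this isomer, with the formyl group trans to both neighbouring carbon substituents, should also be the most stable one, so aldol reversibility or enamine epimerisation at C1' works in favour of 8. The step needs chemoselectivity (aldehyde as donor, ketone as acceptor) and needs 4 to be withheld until 7 is consumed, so that no open-chain aldehyde is alkylated. In the second stage the same catalyst converts 8 into an iminium ion that is attacked by C4 of 4, the only nucleophilic C–H carbon of this vinylogous acid, and loss of proline gives the alkylidene triketone 9 (Knoevenagel condensation). Hantzsch ester transfers hydride to C7' of 9 as it forms, the known three-component reductive alkylation of cyclic 1,3-diones, which forestalls Michael addition of a second molecule of 4, γ-deprotonation at C1' and loss of the tertiary hydroxyl. No stereocentre is formed in the second stage, and the neutral conditions at room temperature leave the prenyl and isopropenyl olefins, the tertiary alcohol and the enols untouched.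

## Compound list

1 | phloroglucinol (benzene-1,3,5-triol) | Oc1cc(O)cc(O)c1 | starting material
2 | phlorisovalerophenone, 3-methyl-1-(2,4,6-trihydroxyphenyl)butan-1-one | CC(C)CC(=O)c1c(O)cc(O)cc1O | intermediate
3 | monoprenyl phlorisovalerophenone, 3-methyl-1-[2,4,6-trihydroxy-3-(3-methylbut-2-en-1-yl)phenyl]butan-1-one | CC(C)CC(=O)c1c(O)cc(O)c(CC=C(C)C)c1O | intermediate
4 | 3,5-dihydroxy-2-(3-methylbutanoyl)-6,6-bis(3-methylbut-2-en-1-yl)cyclohexa-2,4-dien-1-one | CC(C)CC(=O)C1=C(O)C=C(O)C(CC=C(C)C)(CC=C(C)C)C1=O | intermediate
5 | (S)-(−)-limonene, (4S)-1-methyl-4-(prop-1-en-2-yl)cyclohex-1-ene | CC1=CC[C@H](CC1)C(C)=C | starting material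
6 | limonene secondary ozonide, (4S)-1-methyl-4-(prop-1-en-2-yl)-7,8,9-trioxabicyclo[4.2.1]nonane (both bridgehead diastereomers) | CC12CC[C@H](C(C)=C)CC(OO1)O2 | intermediate
7 | (3S)-6-oxo-3-(prop-1-en-2-yl)heptanal | C=C(C)[C@H](CC=O)CCC(C)=O | intermediate
8 | (1R,2S,5S)-2-hydroxy-2-methyl-5-(prop-1-en-2-yl)cyclopentane-1-carbaldehyde | C=C(C)[C@H]1CC[C@](C)(O)[C@@H]1C=O | intermediate
9 | 5-hydroxy-6-{[(1R,2S,5S)-2-hydroxy-2-methyl-5-(prop-1-en-2-yl)cyclopentyl]methylidene}-4-(3-methylbutanoyl)-2,2-bis(3-methylbut-2-en-1-yl)cyclohex-4-ene-1,3-dione (geometry of the exocyclic olefin not defined) | C=C(C)[C@H]1CC[C@](C)(O)[C@@H]1C=C2C(O)=C(C(=O)CC(C)C)C(=O)C(CC=C(C)C)(CC=C(C)C)C2=O | intermediate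
10 | CNP0332156.1, 3,5-dihydroxy-4-{[(1R,2S,5S)-2-hydroxy-2-methyl-5-(prop-1-en-2-yl)cyclopentyl]methyl}-2-(3-methylbutanoyl)-6,6-bis(3-methylbut-2-en-1-yl)cyclohexa-2,4-dien-1-one | C=C(C)[C@H]1CC[C@](C)(O)[C@@H]1CC1=C(O)C(CC=C(C)C)(CC=C(C)C)C(=O)C(C(=O)CC(C)C)=C1O | target

## Step count and least certain steps

Total step count: 4. Longest linear sequence: 3 steps (steps 1, 2 and 4, from 1 to 10); the second branch is 2 steps (steps 3 and 4, from 5 to 10).

**Step 4 (key step).** Several processes may go wrong:
- Dehydration of the tertiary aldol through the enamine/iminium (E1cB) before or during the coupling. This would divert material to the conjugated enal and, after condensation with 4, into oxa-6π electrocyclisation.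
- Insufficient facial selectivity of the ring closure relative to C5', closure to the trans aldol, or a catalyst–substrate mismatch. Any of these would carry C1'/C2' diastereomers into the product.
- Slow aldolisation onto the ketone, so that open-chain aldehyde is alkylated in the second stage.
- Michael addition of a second molecule of 4 to 9 outrunning hydride transfer.

The fallback sets out from 7 and comes back to the route at 8. Piperidine/AcOH in toluene should condense 7 to the enal (5R)-2-methyl-5-(prop-1-en-2-yl)cyclopent-1-ene-1-carbaldehyde F1. Weitz–Scheffer epoxidation (H2O2, NaOH, MeOH, 0 °C) should then add oxygen anti to the isopropenyl group and give the epoxy aldehyde (1R,2R,5S)-5-methyl-2-(prop-1-en-2-yl)-6-oxabicyclo[3.1.0]hexane-1-carbaldehyde F2, which fixes C2' by reagent approach. Single-electron reduction with SmI2 (2 equiv, THF/MeOH, −78 °C), as used for α,β-epoxy ketones, should cleave the Cα–O bond. Protonation of the enolate and equilibration of the α-centre with a mild amine base to the arrangement trans to the isopropenyl group should then give isolated 8. This 8 is carried through the second stage of step 4 (4, proline, Hantzsch ester) to 10.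

**Step 2.** The likely problems are poor regioselectivity of the second prenylation (free ring carbon instead of the already prenylated carbon), competing O-prenylation, over-alkylation of 4 at C4, and oxidative loss of 4 during isolation.

The fallback reverses the order of union and dearomatisation. It sets out from 2 (together with 8, generated from 7 as in the first stage of step 4) and comes back to the route at 10. Reductive alkylation of excess 2 with 8 under the second-stage conditions of step 4 would pass through the o-quinone methide 6-{[(1R,2S,5S)-2-hydroxy-2-methyl-5-(prop-1-en-2-yl)cyclopentyl]methylidene}-3,5-dihydroxy-4-(3-methylbutanoyl)cyclohexa-2,4-dien-1-one F3. This would give the aromatic 1-[2,4,6-trihydroxy-3-{[(1R,2S,5S)-2-hydroxy-2-methyl-5-(prop-1-en-2-yl)cyclopentyl]methyl}phenyl]-3-methylbutan-1-one F4. NaOMe and prenyl bromide (2 equiv) in MeOH would then place both prenyl groups on the single remaining ring C–H carbon. The first gives the aromatic monoprenyl compound 1-[2,4,6-trihydroxy-3-{[(1R,2S,5S)-2-hydroxy-2-methyl-5-(prop-1-en-2-yl)cyclopentyl]methyl}-5-(3-methylbut-2-en-1-yl)phenyl]-3-methylbutan-1-one F5. The second, with dearomatisation, is favoured at the prenylated carbon over the carbon bearing the bulky β-branched cyclopentylmethyl group, and gives 10.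

**Step 3.** The likely problems are over-oxidation (ozone attacking the isopropenyl group once the ring olefin is consumed or in competition with it), incomplete reduction of peroxidic intermediates, and self-condensation of 7 on storage.

The fallback sets out from 5 and comes back to the route at 7. Epoxidation with mCPBA (1 equiv, CH2Cl2, 0 °C), which is selective for the trisubstituted olefin, would give (4S)-limonene 1,2-oxide, (4S)-1-methyl-4-(prop-1-en-2-yl)-7-oxabicyclo[4.1.0]heptane F6, as a cis/trans mixture in which both isomers converge. Cleavage with H5IO6 in THF/H2O, through the diol, would deliver 7 without an electrophile that can touch the isopropenyl group.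

## Further compounds

F1 | step 4 | (5R)-2-methyl-5-(prop-1-en-2-yl)cyclopent-1-ene-1-carbaldehyde | C=C(C)[C@H]1CCC(C)=C1C=O
F2 | step 4 | (1R,2R,5S)-5-methyl-2-(prop-1-en-2-yl)-6-oxabicyclo[3.1.0]hexane-1-carbaldehyde (oxirane trans to isopropenyl) | C=C(C)[C@H]1CC[C@]2(C)O[C@]12C=O
F3 | step 2 | 6-{[(1R,2S,5S)-2-hydroxy-2-methyl-5-(prop-1-en-2-yl)cyclopentyl]methylidene}-3,5-dihydroxy-4-(3-methylbutanoyl)cyclohexa-2,4-dien-1-one (o-quinone methide, olefin geometry not defined) | C=C(C)[C@H]1CC[C@](C)(O)[C@@H]1C=C2C(=O)C=C(O)C(C(=O)CC(C)C)=C2O
F4 | step 2 | 1-[2,4,6-trihydroxy-3-{[(1R,2S,5S)-2-hydroxy-2-methyl-5-(prop-1-en-2-yl)cyclopentyl]methyl}phenyl]-3-methylbutan-1-one | C=C(C)[C@H]1CC[C@](C)(O)[C@@H]1Cc1c(O)cc(O)c(C(=O)CC(C)C)c1O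
F5 | step 2 | 1-[2,4,6-trihydroxy-3-{[(1R,2S,5S)-2-hydroxy-2-methyl-5-(prop-1-en-2-yl)cyclopentyl]methyl}-5-(3-methylbut-2-en-1-yl)phenyl]-3-methylbutan-1-one | C=C(C)[C@H]1CC[C@](C)(O)[C@@H]1Cc1c(O)c(CC=C(C)C)c(O)c(C(=O)CC(C)C)c1O
F6 | step 3 | (4S)-limonene 1,2-oxide, (4S)-1-methyl-4-(prop-1-en-2-yl)-7-oxabicyclo[4.1.0]heptane (cis/trans mixture) | CC12CC[C@H](C(C)=C)CC1O2
A1 | alternative 1 | (1S,2R,3S)-2-(iodomethyl)-1-methyl-3-(prop-1-en-2-yl)cyclopentan-1-ol | C=C(C)[C@H]1CC[C@](C)(O)[C@@H]1CI
A2 | alternative 2 | 4-[(2E)-3,7-dimethylocta-2,6-dien-1-yl]-3,5-dihydroxy-2-(3-methylbutanoyl)-6,6-bis(3-methylbut-2-en-1-yl)cyclohexa-2,4-dien-1-one | CC(C)=CCC/C(C)=C/CC1=C(O)C(CC=C(C)C)(CC=C(C)C)C(=O)C(C(=O)CC(C)C)=C1O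
A3 | alternative 3 | (2R,3S)-3-(prop-1-en-2-yl)-2-[(2,4,6-trimethoxyphenyl)methyl]cyclopentan-1-one | C=C(C)[C@H]1CCC(=O)[C@@H]1Cc1c(OC)cc(OC)cc1OC
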